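The carbon shared by the bromocyclohexane (ring A) and the oxepane (ring B) that bears the methyl group and the ether oxygen (C7, O1) is a disguised methyl ketone. Everything rests on alkylating that carbonyl oxygen and closing ring A in one flask: the ketone oxygen of an acyclic bromo keto allylsilane opens a silyl-activated bromovinyl epoxide at its allylic carbon, the later OCH(CH2Br) carbon C2 (O1–C2, inversion), and the tethered allylsilane traps the resulting oxocarbenium ion through a chair at the later ring-fusion CH, C6 (C6–C7). The step builds ring A and sets C6 and C7; its precursor holds no ring of the target. Ring B is closed last by chromium-mediated vinyl addition.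

Key step: step 8

Remark on locants: C1 = CH2Br carbon, C2 = OCH, C3 = C(=CH2), C15 = methylidene carbon, C4 = CHOH, C5 = CH2 of ring B, C6 = ring-fusion CH, C7 = ring-fusion C(CH3)O, C8 and C9 = CH2 groups of ring A, C10 = CHBr, C11 = C(CH3)2, O1 = ether oxygen.
Assumption: (S)-2-vinyloxirane is bought as the single enantiomer (it is also the epoxide left by hydrolytic kinetic resolution of the cheap racemate).
Remark: the cross metathesis of step 5 should give 8 as an E/Z mixture (E drawn); both isomers end as the same vinyl group in step 8.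

Step 1
Reactants: 1 methyl 3,3-dimethylpent-4-enoate
Product: 2 3,3-dimethylpent-4-enal
Conditions: i-Bu2AlH (DIBAL-H, 1.05 equiv), CH2Cl2, −78 °C; aq. potassium sodium tartrate (KNaC4H4O6)
Reagents that add atoms: none
Why: Partial hydride reduction of the ester at −78 °C (DIBAL-H ester-to-aldehyde reduction) should stop at the aluminium hemiacetal, which releases the aldehyde on work-up; no stereocenter is formed.

Step 2
Reactants: 2 3,3-dimethylpent-4-enal
Product: 4 (R)-2-bromo-3,3-dimethylpent-4-en-1-ol, via (R)-2-bromo-3,3-dimethylpent-4-enal 3 (not isolated)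
Conditions: (2S,5S)-2,5-diphenylpyrrolidine (20 mol%), 4,4-dibromo-2,6-di-tert-butylcyclohexa-2,5-dien-1-one (1.0 equiv), PhCO2H (20 mol%), H2O (2 equiv), CH2Cl2/pentane 1:1, −40 °C; then NaBH4, MeOH, −40 to 0 °C
Reagents that add atoms: 4,4-dibromo-2,6-di-tert-butylcyclohexa-2,5-dien-1-one, CC(C)(C)C1=CC(Br)(Br)C=C(C(C)(C)C)C1=O
Why: Organocatalytic enamine α-bromination, in which the twofold-symmetric amine shields one face of the E-enamine so that the mild Br+ donor should enter from the open face and set the future C10 center (R here, S from step 4 on by a priority change only); immediate borohydride reduction fixes the labile α-bromo aldehyde as the bromohydrin.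

Step 3
Reactants: 4 (R)-2-bromo-3,3-dimethylpent-4-en-1-ol
Product: 5 (R)-2-bromo-3,3-dimethylpent-4-en-1-yl trifluoromethanesulfonate
Conditions: Tf2O (1.1 equiv), 2,6-lutidine (1.3 equiv), CH2Cl2, −78 °C; used at once
Reagents that add atoms: trifluoromethanesulfonic anhydride, O=S(=O)(OS(=O)(=O)C(F)(F)F)C(F)(F)F
Why: O-Sulfonylation of the primary alcohol gives the most reactive leaving group for a β-branched primary carbon and does not touch the stereocenter.

Step 4
Reactants: 5 (R)-2-bromo-3,3-dimethylpent-4-en-1-yl trifluoromethanesulfonate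
Product: 7 (S)-5-bromo-6,6-dimethyloct-7-en-2-one, via N,N-dimethylhydrazone 6 (not isolated)
Conditions: acetone N,N-dimethylhydrazone (1.5 equiv), LiN(i-Pr)2 (LDA, 1.5 equiv), THF, −78 °C; then 5, −78 to −40 °C; then pH 4.5 acetate buffer, THF, 23 °C
Reagents that add atoms: acetone N,N-dimethylhydrazone, CC(C)=NN(C)C; water, O
Why: SN2 C-alkylation of the lithium azaenolate at the primary triflate (metalated hydrazone alkylation) should outrun any attack at the neopentyl secondary bromide, and mild hydrolysis then frees the methyl ketone without touching the C–Br stereocenter.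

Step 5
Reactants: 7 (S)-5-bromo-6,6-dimethyloct-7-en-2-one
Product: 8 (5S,7E)-5-bromo-6,6-dimethyl-9-(trimethylsilyl)non-7-en-2-one
Conditions: allyltrimethylsilane (5 equiv), second-generation Grubbs catalyst RuCl2(=CHPh)(PCy3)(H2IMes) (5 mol%), CH2Cl2, 40 °C
Reagents that add atoms: allyltrimethylsilane, C=CC[Si](C)(C)C
Why: Olefin cross metathesis of the hindered vinyl group, which cannot homodimerise, with an excess of the reactive allylsilane should give the allylsilane with loss of ethene; no stereocenter is involved.

Step 6
Reactants: 9 (S)-2-vinyloxirane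
Product: 10 (2R)-2-(1,2-dibromoethyl)oxirane (both epimers at the CHBr carbon)
Conditions: Br2 (1.0 equiv), CH2Cl2, −78 °C
Reagents that add atoms: bromine, BrBr
Why: Electrophilic anti addition of bromine to the vinyl group leaves the epoxide stereocenter untouched (its descriptor changes from S to R by priority only); the new CHBr center is erased in step 7.

Step 7
Reactants: 10 (2R)-2-(1,2-dibromoethyl)oxirane
Product: 11 (R)-2-(1-bromoethenyl)oxirane
Conditions: DBU (1.2 equiv), Et2O, 0 to 23 °C; distilled
Reagents that add atoms: none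
Why: E2 dehydrobromination should remove the more acidic proton on the CHBr carbon next to the epoxide together with the primary bromide, giving the 2-bromo-1-alkene with the epoxide stereocenter intact.

Step 8
Reactants: 8 (5S,7E)-5-bromo-6,6-dimethyl-9-(trimethylsilyl)non-7-en-2-one; 11 (R)-2-(1-bromoethenyl)oxirane
Product: 14 (2S)-3-bromo-2-{[(1S,2S,4S)-4-bromo-2-ethenyl-1,3,3-trimethylcyclohexyl]oxy}but-3-en-1-ol, via silyloxy oxocarbenium triflate 12 (not isolated), via O-trimethylsilyl ether 13 (not isolated)
Conditions: 8, Me3SiOTf (0.5 equiv), 2,6-di-tert-butyl-4-methylpyridine (0.2 equiv), CH2Cl2, −78 °C; slow addition of 11 (2.5 equiv), −78 to −40 °C; then K2CO3 (cat.), MeOH, 0 °C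
Reagents that add atoms: none
Why: Proposed new method: Me3SiOTf silylates the epoxide oxygen of 11, the carbonyl oxygen of 8 attacks the allylic carbon C2 with inversion (O1–C2), and the silyloxy oxocarbenium ion 12 (free or resting as its 1,3-dioxolane) is captured at C7 by the γ-carbon C6 of the tethered allylsilane, whose silyl group then regenerates the catalyst. The closest known reaction types are the Lewis-acid ketalisation of ketones by epoxides and the intramolecular Hosomi–Sakurai reaction of ketal-derived oxocarbenium ions (silyl-modified Sakurai reaction). Ring A closes in a 6-exo-trig mode with respect to the allylsilane double bond through a chair. C2 is controlled by the epoxide stereocenter (inversion); C6 and C7 are controlled by the C10 bromide, which sits equatorial in the chair together with the alkene and the in-plane alkoxy arm of the oxocarbenium ion, so that the C7 methyl group should go axial and O1 and the new vinyl group end trans-diequatorial. The step needs O-alkylation of the ketone at the allylic and not the primary epoxide carbon, which the allylic activation by the bromovinyl group and the silyl activation should secure, and it needs this to precede C-allylation, which Me3SiOTf does not promote on a free ketone at this temperature.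

Step 9
Reactants: 14 (2S)-3-bromo-2-{[(1S,2S,4S)-4-bromo-2-ethenyl-1,3,3-trimethylcyclohexyl]oxy}but-3-en-1-ol
Product: 15 (1S,2S,4S)-4-bromo-1-{[(2S)-1,3-dibromobut-3-en-2-yl]oxy}-2-ethenyl-1,3,3-trimethylcyclohexane
Conditions: CBr4 (1.3 equiv), PPh3 (1.4 equiv), CH2Cl2, 0 °C
Reagents that add atoms: carbon tetrabromide, BrC(Br)(Br)Br
Why: Appel reaction, in which bromide displaces the primary alkoxyphosphonium group without involving any stereocenter.

Step 10
Reactants: 15 (1S,2S,4S)-4-bromo-1-{[(2S)-1,3-dibromobut-3-en-2-yl]oxy}-2-ethenyl-1,3,3-trimethylcyclohexane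
Product: 16 2-[(1S,3S,6S)-3-bromo-6-{[(2S)-1,3-dibromobut-3-en-2-yl]oxy}-2,2,6-trimethylcyclohexyl]ethan-1-ol
Conditions: 9-BBN (1.3 equiv), THF, 0 to 23 °C; then NaBO3·4H2O, THF/H2O, 23 °C
Reagents that add atoms: sodium perborate (used as the tetrahydrate), [Na+].[Na+].O[B-]1(O)OO[B-](O)(O)OO1
Why: Anti-Markovnikov hydroboration–oxidation, in which the bulky borane should add only to the monosubstituted vinyl group and not to the electron-poor 2-bromoalkene, while the mild perborate oxidation spares the alkyl bromides; no stereocenter is formed.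

Step 11
Reactants: 16 2-[(1S,3S,6S)-3-bromo-6-{[(2S)-1,3-dibromobut-3-en-2-yl]oxy}-2,2,6-trimethylcyclohexyl]ethan-1-ol
Product: 17 2-[(1S,3S,6S)-3-bromo-6-{[(2S)-1,3-dibromobut-3-en-2-yl]oxy}-2,2,6-trimethylcyclohexyl]acetaldehyde
Conditions: Dess–Martin periodinane (1.3 equiv), CH2Cl2, 0 to 23 °C
Reagents that add atoms: none
Why: Dess–Martin oxidation of the primary alcohol to the aldehyde under neutral conditions; the aldehyde has no α-stereocenter to lose.

Step 12
Reactants: 17 2-[(1S,3S,6S)-3-bromo-6-{[(2S)-1,3-dibromobut-3-en-2-yl]oxy}-2,2,6-trimethylcyclohexyl]acetaldehyde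
Product: 18 (2R,4R,5aS,7S,9aS)-7-bromo-2-(bromomethyl)-6,6,9a-trimethyl-3-methylidenedecahydro-1-benzoxepin-4-ol
Conditions: CrCl2 (6 equiv), NiCl2 (2 mol%), DMSO/THF 3:1, 23 °C, 0.005 M
Reagents that add atoms: none
Why: Intramolecular Nozaki–Hiyama–Kishi reaction, in which the alkenylchromium species formed from the 2-bromoalkene under nickel catalysis should add to the aldehyde, close the seven-membered ring B at C3–C4 and deliver the exocyclic methylene and the C4 hydroxyl at once; the C4 configuration (R wanted) rests on substrate control, the chromium alkoxide being expected pseudo-axial to avoid allylic strain with the methylene group.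

Compound list
1 | methyl 3,3-dimethylpent-4-enoate | COC(=O)CC(C)(C)C=C | starting material
2 | 3,3-dimethylpent-4-enal | O=CCC(C)(C)C=C | intermediate
3 | (R)-2-bromo-3,3-dimethylpent-4-enal | O=C[C@H](Br)C(C)(C)C=C | intermediate
4 | (R)-2-bromo-3,3-dimethylpent-4-en-1-ol | OC[C@H](Br)C(C)(C)C=C | intermediate
5 | (R)-2-bromo-3,3-dimethylpent-4-en-1-yl trifluoromethanesulfonate | O=S(=O)(OC[C@H](Br)C(C)(C)C=C)C(F)(F)F | intermediate
6 | (S)-5-bromo-6,6-dimethyloct-7-en-2-one N,N-dimethylhydrazone | CN(C)N=C(C)CC[C@H](Br)C(C)(C)C=C | intermediate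
7 | (S)-5-bromo-6,6-dimethyloct-7-en-2-one | CC(=O)CC[C@H](Br)C(C)(C)C=C | intermediate
8 | (5S,7E)-5-bromo-6,6-dimethyl-9-(trimethylsilyl)non-7-en-2-one | CC(=O)CC[C@H](Br)C(C)(C)/C=C/C[Si](C)(C)C | intermediate
9 | (S)-2-vinyloxirane | C=C[C@H]1CO1 | starting material
10 | (2R)-2-(1,2-dibromoethyl)oxirane (both epimers at the CHBr carbon) | BrCC(Br)[C@H]1CO1 | intermediate
11 | (R)-2-(1-bromoethenyl)oxirane | C=C(Br)[C@H]1CO1 | intermediate
12 | silyloxy oxocarbenium triflate from 8 and 11 (O1 of the ketone bonded to C2) | CC(=[O+][C@@H](CO[Si](C)(C)C)C(Br)=C)CC[C@H](Br)C(C)(C)/C=C/C[Si](C)(C)C.[O-]S(=O)(=O)C(F)(F)F | intermediate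
13 | O-trimethylsilyl ether of 14 | C=C[C@H]1C(C)(C)[C@@H](Br)CC[C@]1(C)O[C@@H](CO[Si](C)(C)C)C(Br)=C | intermediate
14 | (2S)-3-bromo-2-{[(1S,2S,4S)-4-bromo-2-ethenyl-1,3,3-trimethylcyclohexyl]oxy}but-3-en-1-ol | C=C[C@H]1C(C)(C)[C@@H](Br)CC[C@]1(C)O[C@@H](CO)C(Br)=C | intermediate
15 | (1S,2S,4S)-4-bromo-1-{[(2S)-1,3-dibromobut-3-en-2-yl]oxy}-2-ethenyl-1,3,3-trimethylcyclohexane | C=C[C@H]1C(C)(C)[C@@H](Br)CC[C@]1(C)O[C@@H](CBr)C(Br)=C | intermediate
16 | 2-[(1S,3S,6S)-3-bromo-6-{[(2S)-1,3-dibromobut-3-en-2-yl]oxy}-2,2,6-trimethylcyclohexyl]ethan-1-ol | OCC[C@H]1C(C)(C)[C@@H](Br)CC[C@]1(C)O[C@@H](CBr)C(Br)=C | intermediate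
17 | 2-[(1S,3S,6S)-3-bromo-6-{[(2S)-1,3-dibromobut-3-en-2-yl]oxy}-2,2,6-trimethylcyclohexyl]acetaldehyde | O=CC[C@H]1C(C)(C)[C@@H](Br)CC[C@]1(C)O[C@@H](CBr)C(Br)=C | intermediate
18 | (2R,4R,5aS,7S,9aS)-7-bromo-2-(bromomethyl)-6,6,9a-trimethyl-3-methylidenedecahydro-1-benzoxepin-4-ol | C=C1[C@H](O)C[C@H]2C(C)(C)[C@@H](Br)CC[C@]2(C)O[C@H]1CBr | target

Total step count: 12. Longest linear sequence: 10 steps (1 → 2 → 4 → 5 → 7 → 8 → 14 → 15 → 16 → 17 → 18); the epoxide 11 is made in 2 steps from 9.

Steps most likely to fail

Step 8. The ketone oxygen may lose the competition for the activated epoxide to epoxide rearrangement or oligomerisation. Attack may also go to the primary epoxide carbon or in an SN2′ sense. The chair closure may show poor facial selectivity at C7 or be overtaken by protodesilylation. The fallback uses known chemistry and separates the two events; it sets out from 8 and 11 and comes back at 14. 8 and 11 are condensed with catalytic BF3·OEt2 (CH2Cl2, −30 °C), the established ketone–epoxide route to 1,3-dioxolanes with inversion at the allylic epoxide carbon. The ketal (4S)-4-(1-bromoethenyl)-2-[(3S,5E)-3-bromo-4,4-dimethyl-7-(trimethylsilyl)hept-5-en-1-yl]-2-methyl-1,3-dioxolane F1 is isolated as a mixture of ketal epimers. F1 is then treated with TiCl4 (CH2Cl2, −78 °C), which should bind the less hindered primary oxygen, open the ketal to the oxocarbenium ion and let the allylsilane close ring A (ketal-initiated Hosomi–Sakurai cyclisation), giving 14 after aqueous work-up.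

Step 12. The ring-closing addition may show poor facial selectivity at C4, and the slow seven-membered closure may be overtaken by protonation of the alkenylchromium species. The fallback sets out from 17 and comes back at 18; it replaces substrate control by reagent control. The chromium-mediated closure is run without regard to selectivity. The mixture of 18 and its C4 epimer (2R,4S,5aS,7S,9aS)-7-bromo-2-(bromomethyl)-6,6,9a-trimethyl-3-methylidenedecahydro-1-benzoxepin-4-ol F2 is oxidised with Dess–Martin periodinane to the enone (2R,5aS,7S,9aS)-7-bromo-2-(bromomethyl)-6,6,9a-trimethyl-3-methylideneoctahydro-1-benzoxepin-4(2H)-one F3. F3 is reduced with catecholborane and (S)-2-methyl-CBS-oxazaborolidine (toluene, −78 °C; Corey–Bakshi–Shibata reduction, the methylidene-bearing carbon acting as the large group), which should give the (4R)-alcohol 18.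

Step 4. The strongly basic azaenolate may cause E2 loss of triflic acid or attack bromine instead of the β-branched primary carbon, and bromonium participation may erode the C10 configuration. The fallback sets out from 5 and comes back at 7; it replaces the enolate alkylation by a copper-catalysed coupling and an oxidation. 5 is coupled with allylmagnesium bromide under Li2CuCl4 catalysis (THF, −78 °C) to (S)-5-bromo-6,6-dimethylocta-1,7-diene F4. The unhindered terminal alkene of F4 is then oxidised to the methyl ketone by a Wacker oxidation (PdCl2, CuCl, O2, DMF/H2O), the vinyl group on the quaternary carbon being too hindered to react, to give 7.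

Further compounds
F1 | step 8 | (4S)-4-(1-bromoethenyl)-2-[(3S,5E)-3-bromo-4,4-dimethyl-7-(trimethylsilyl)hept-5-en-1-yl]-2-methyl-1,3-dioxolane | CC1(CC[C@H](Br)C(C)(C)/C=C/C[Si](C)(C)C)OC[C@@H](C(Br)=C)O1
F2 | step 12 | (2R,4S,5aS,7S,9aS)-7-bromo-2-(bromomethyl)-6,6,9a-trimethyl-3-methylidenedecahydro-1-benzoxepin-4-ol | C=C1[C@@H](O)C[C@H]2C(C)(C)[C@@H](Br)CC[C@]2(C)O[C@H]1CBr
F3 | step 12 | (2R,5aS,7S,9aS)-7-bromo-2-(bromomethyl)-6,6,9a-trimethyl-3-methylideneoctahydro-1-benzoxepin-4(2H)-one | C=C1C(=O)C[C@H]2C(C)(C)[C@@H](Br)CC[C@]2(C)O[C@H]1CBr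
F4 | step 4 | (S)-5-bromo-6,6-dimethylocta-1,7-diene | C=CCC[C@H](Br)C(C)(C)C=C
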